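Readings and results are calculated for substances that don't exist; the scatter is artificial.

We cannot have the reagent run out if it is taken one for one, because 40.0 mM of it stands against 20 mM of substrate, and half of the charge survives even complete conversion. That keeps reagent in the flask but does not keep it constant, and a single earlier run at a single reagent charge shows no order, so it is a working assumption of ours that the substrate decays pseudo-first-order, with a rate proportional to reagent.

all flasks: substrate 20 mM
- south-west: reagent 80 mM; capture agent 1 mM; temperature 70 °C; run made earlier
- alpha: reagent 40.0 mM; capture agent 1.00 mM; temperature 80 °C; time 8.0 min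
- eta: reagent 40.0 mM; capture agent 1.00 mM; temperature 90 °C; time 8.0 min
- theta: reagent 40.0 mM; capture agent 1.00 mM; temperature 70 °C; time 8.0 min

south-west run (percent of the substrate charged)

| time / s | substrate / % | intermediate B / % | intermediate A / % | target / % |
|---|---|---|---|---|
| 10.0 | 89.8 | 6.7 | 3.4 | 0.1 |
| 20.0 | 81.8 | 11.6 | 6.5 | 0 |
| 30.0 | 73.1 | 16.1 | 9.8 | 0 |
| 40.0 | 67.3 | 18.6 | 12.3 | 1.5 |
| 50.0 | 60.8 | 24.5 | 15.2 | 1.3 |

(scatter of a reading: 1 percentage point)

- the earlier runs do not show what temperature does; that part of a forecast is a guess

* which of these there is most of at the end, counted by the substrate in it, alpha (intermediate B / target / intermediate A / substrate)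
* which of these there is most of at the end, counted by the substrate in it, eta (intermediate B / target / intermediate A / substrate)
* which of these there is most of at the end, counted by the substrate in it, theta (intermediate B / target / intermediate A / substrate)
* the largest of these amounts at the end, in percent of the substrate charged, alpha
* the largest of these amounts at the end, in percent of the substrate charged, eta
* the largest of these amounts at the end, in percent of the substrate charged, theta

The south-west run falls to 60.8 % at 50.0 s, which reads as a rate constant of 0.597 min⁻¹ at 80 mM reagent. We fold theta's givens into one number: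

lifetime count = rate constant × (reagent in theta / reagent in the south-west run) × time = 2.39

We call this the lifetime count: the number of substrate lifetimes the flask holds at its charged reagent. Substrate left is then exp(−count), or exp(−count/2) if the reagent sinks to the floor above:

theta, substrate left: 9.18 % to 30.3 %

The readings put 61.7 % of the converted substrate into intermediate B, so we expect 43.0 % to 56.0 % of it in theta, more than substrate. Is one number enough? The readings span 0.497 lifetimes against a count of 2.39, and the count has no term for a way back or for temperature, so for alpha and eta we give no number of our own.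

The forecast names intermediate B for theta at 52 % (42 % to 60 %), and intermediate B for alpha at 57 % and intermediate B for eta at 57 %: “B should therefore lead in all three runs”.

The flasks give substrate at 42.9 % in alpha, target at 41.1 % in eta, and substrate at 45.1 % in theta.

    substrate + reagent ⇌ intermediate B (K = 23.0 M⁻¹, k = 5.30 M⁻¹ min⁻¹, Ea = 55.0 kJ mol⁻¹, ΔH = −39.0 kJ mol⁻¹)
    intermediate A → target (k = 0.0900 min⁻¹, Ea = 91.0 kJ mol⁻¹)
    reagent + intermediate A ⇌ intermediate C (K = 29.0 M⁻¹, k = 0.570 M⁻¹ min⁻¹, Ea = 79.0 kJ mol⁻¹, ΔH = −25.0 kJ mol⁻¹)
    substrate + reagent ⇌ intermediate A (K = 13.0 M⁻¹, k = 3.30 M⁻¹ min⁻¹, Ea = 54.0 kJ mol⁻¹, ΔH = 2.00 kJ mol⁻¹)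
    capture agent + intermediate A → trapped intermediate (k = 14.0 M⁻¹ min⁻¹, Ea = 57.0 kJ mol⁻¹)
    reagent + intermediate B → side product (k = 0.140 M⁻¹ min⁻¹, Ea = 74.0 kJ mol⁻¹)
    (constants at 70 °C)

Both steps out of the substrate run both ways. Theta's 45.1 % of substrate stands above our 30.3 %, and it corresponds to 0.797 lifetimes against the count of 2.39. The neighbouring flask is theta left until 15 min. Its count, scaled by the ratio of the times, is 4.48, which reckons substrate left at 1.13 % to 10.6 %. That flask still holds 40.4 % of substrate, or 0.906 lifetimes.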